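Count the nucleophile, not the base.

    electrophile + nucleophile → acid set free + target (k1 = 10.0 /M/s)
    nucleophile + acid set free ⇌ protonated nucleophile, settled at all times (K2 = 1.1 × 10⁶ /M)
    acid set free + free base ⇌ salt of the base, settled at all times (K3 = 160 /M)
    gas ⇌ nucleophile, rate k4*(csat - [nucleophile]) (k4 = 0.0983 /s, csat = 3.0 mM)
    free base + target → over-reaction product (k5 = 1.74 /M/s)

the same everywhere: electrophile 14 mM; gas 3.0 mM (held); time 20 s
- oak: free base 1.10 equiv
- larch: free base 1.40 equiv
- birch: free base 1.90 equiv

1. part of the electrophile that has reacted at the end, oak
2. part of the electrophile that has reacted at the end, larch
3. part of the electrophile that has reacted at the end, birch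
4. what raising the equivalents of free base from its lowest to its highest value here does to the part of the electrophile that has reacted (changes below 5 percentage points count as none) (it rises / it falls / no change)

I ranked the events by time at the charged amounts, fastest first. The two acid balances stand lowest because they hold at every instant. I supposed at first that the acid goes to the nucleophile, so that each electrophile turned costs two nucleophiles: one is substituted and one is protonated.

Next comes the dissolved nucleophile, fed by the gas and drawn down twice over by the electrophile:

uptake time = 1 / (0.0983 /s + 2 × 10.0 /M/s × 14 mM) = 2.64 s

level = 0.0983 /s × 3.0 mM × uptake time = 0.780 mM

I call this the supply level, the dissolved nucleophile at which transfer from the gas just pays for two nucleophiles per electrophile turned; it is a quasi-steady state.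

The supposition held. At that level the nucleophile outbids the free base for acid 348 to one in oak and 201 to one in birch, so nearly all of the acid sits on the nucleophile.

Higher up, target goes on to over-reaction product with a half-life of 26 s in oak, a step that takes no electrophile.

On the top rung, the electrophile's half-life at the supply level is 88.9 s, longer than the 20 s of the run, so I kept its charge in the reckoning. The nucleophile it meets, summed over the run after the uptake lag, is:

exposure = level × (time − uptake time × (1 − e^(−time / uptake time))) = 0.0135 M·s

Free base stands in neither line, so I reckoned 12.7 % for oak, 12.7 % for larch and 12.7 % for birch. I estimated the effect of the base's small share of the acid at about 0.026 percentage points from oak to birch, less than the 5 points that counts, so my trend was: no change.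

The forecast, higher than my figure, gave 13.1 %, 13.1 % and 13.2 % for oak, larch and birch, with no change, reasoning that “the acid therefore sits on the nucleophile”.

The simulation gave 13.1 %, 13.1 % and 13.1 % for oak, larch and birch, and raising the free base from oak's equivalents to birch's brought no change, a change of 0.0073 points. In birch, neither the association of acid with free base nor the over-reaction makes a difference to the electrophile reacted. Oak's dissolved nucleophile read 0.784 mM at 10.0 s, against a supply level of 0.780 mM.

For oak read at 5.0 s, the same level and uptake time give an exposure of 2.15 mM·s and so 2.13 % reacted. The simulation gives 2.13 %.

The rate constants are those of an exercise, and the outcome is calculated.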